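If the next run is to be spent on one change to the flask, we want a rule that reads target from substrate without our knowing how much reagent stands in the reaction phase at each moment.

- south: substrate 1 M; reagent in the second phase 3 M; run made earlier
- flask: substrate 2.0 M; reagent in the second phase 3.00 M; time 15 h; volume of the second phase over the first 1.0

south run (percent of the substrate charged)

| time / h | target / % | substrate / % |
|---|---|---|
| 5.00 | 2.0 | 97.7 |
| 10.0 | 5.4 | 93.7 |
| 15.0 | 9.5 | 88.6 |
| 20.0 | 12.1 | 84.1 |

(standard deviation of a reading: 0.3 percentage points)

- in the second phase: reagent in the second phase; everything else is in the first
- charges count per volume of the first phase; a concentration in a rate is the amount of a species over the volume of its own phase; every rate counts per litre of the first phase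
- reactions considered so far: reagent in the reaction phase + target -> over-reacted product; reagent in the reaction phase + target -> over-reaction product; reagent in the reaction phase <-> reagent in the second phase; substrate + reagent in the reaction phase -> target
- the earlier runs hold the two phases in the same ratio of volumes as the flask asked about

* how much target there is at 15 h, in percent of the substrate charged
* the change that raises the amount of target at 15 h, in percent of the substrate charged most ("none" if none brings more than 2 percentage points) (winter / spring / none)
* amount of target at 15 h, in percent of the substrate charged, after winter

Substrate's step and target's two onward steps are each first order in reagent in the reaction phase, so dividing d[target]/dt by d[substrate]/dt cancels that level and the ratio integrates in closed form. With S the fraction of substrate left and κ the selectivity factor, target's loss constant over substrate's, the target fraction is (S − S^κ)/(κ − 1). At small conversion the missing balance is κ times conversion squared over 2, so the last south reading gives κ = 3.01.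

If the flask loses the south percentage by 15 h, the rule gives 9.52 %; if it loses the same molarity, 5.22 %. The south run has one charge of substrate, so its readings do not tell these two cases apart; we carry both as the span of our reckoning and work out the two changes on the first case.

The south readings climb at 0.0108 h⁻¹ in −ln S after a lag of 3.98 h. We expect winter to cut that lag to 1.99 h, so S becomes 86.7 % and target 10.8 %. We expect spring to double −ln S, giving 15.1 %, more than winter, so the next run gets doubled reagent.

The forecast says 8.7 %, spring and 11.8 %, holding that “Doubling the reagent doubles the reagent level”.

The flask gives 8.35 %, with spring best at 4.7 percentage points against 2.2 points for winter, which reaches 10.5 %.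

    reagent in the reaction phase + target → over-reacted product (k = 0.0736 L mol⁻¹ h⁻¹)
    reagent in the reaction phase + target → over-reaction product (k = 0.0492 L mol⁻¹ h⁻¹)
    reagent in the reaction phase ⇌ reagent in the second phase, rate k3*([reagent in the reaction phase] - [reagent in the second phase]/K3) per volume of the first phase (partition coefficient = 5.30, kL = 0.115 h⁻¹)
    substrate + reagent in the reaction phase → target (k = 0.0337 L mol⁻¹ h⁻¹)

At 15 h the flask holds 89.9 % substrate, and κ turns that into 8.62 % target. Left until 6.0 h, the same flask holds 97.3 % substrate, from which κ gives 2.59 %, and its target stands at 2.55 %.

Readings and results were computed for an exercise; noise was put on by code.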